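**Retrosynthetic overview**

1. The target is two hexasubstituted phloroglucinol rings joined by one CH2. Ring A, the butanoyl ring, is numbered by ring positions: position 1 C-butanoyl, position 2 C-OH, position 3 C-CH3, position 4 C-OCH3, position 5 C-CH2 (bridge), position 6 C-OH. Ring B is the acetyl ring and comes from 2,4,6-trihydroxytoluene.
2. Feature used: in ring A the one O-methylated carbon (position 4) lies between the two C-alkylated carbons (positions 3 and 5). Positions 3, 4 and 5 are therefore the α-carbon, carbonyl carbon and α'-carbon of a 1-arylpentan-3-one as its methyl enol ether, and positions 6, 1 and 2 are a malonyl unit. Cutting the ring bonds between positions 2 and 3 and between positions 5 and 6 is a [3+3] Effenberger disconnection.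
3. After the ring closure: Houben–Hoesch butanoylation at position 1 of ring A, the only free ring carbon, then hydrogenolysis of the three O-benzyl groups of ring B.
4. Before it: the enol ether comes from the ketone through its dimethyl ketal; the ketone from the ring B aldehyde by Horner–Wadsworth–Emmons olefination and C=C hydrogenation; the aldehyde from 2,4,6-trihydroxytoluene by formylation, acetylation and benzylation.
5. Ring order: ring B is present from the start; ring A is the only ring formed (step 8).

Key step: step 8

Remark: step 7 is expected to give the enol ether as a mixture of double-bond isomers (pent-3-enyl and pent-2-enyl, E and Z). Compound 10 is written as the (E)-3-methoxypent-3-enyl isomer, and the whole mixture is taken into step 8, because both α-carbons of the former ketone are acylated and every isomer should give the same arene.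

**Route**

Step 1
Reactants: 1 2,4,6-trihydroxytoluene
Product: 3 2,4,6-trihydroxy-3-methylbenzaldehyde, via iminium chloride 2 (not isolated)
Conditions: POCl3, DMF, EtOAc, 0 °C → rt; then H2O, 60 °C
Reagents that add atoms: N,N-dimethylformamide, CN(C)C=O; water, O; phosphoryl chloride, O=P(Cl)(Cl)Cl (chloride of intermediate 2 only)
Why: Vilsmeier–Haack formylation, in which the chloroiminium ion from DMF and POCl3 should attack one of the two equivalent free positions of the triol, the iminium salt 2 deactivating the ring against a second formylation before it is hydrolysed, and formylation ahead of acetylation avoiding the 3-formylchromone pathway of ortho-hydroxyacetophenones.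

Step 2
Reactants: 3 2,4,6-trihydroxy-3-methylbenzaldehyde
Product: 4 3-acetyl-2,4,6-trihydroxy-5-methylbenzaldehyde
Conditions: AcCl, AlCl3, PhNO2–CH2Cl2, 0 °C → rt; aq. HCl
Reagents that add atoms: acetyl chloride, CC(=O)Cl
Why: Friedel–Crafts acylation at the only free ring carbon, which three hydroxyl groups keep nucleophilic despite the formyl group, with any O-acetate expected to undergo Fries rearrangement under the same conditions.

Step 3
Reactants: 4 3-acetyl-2,4,6-trihydroxy-5-methylbenzaldehyde
Product: 5 3-acetyl-2,4,6-tris(benzyloxy)-5-methylbenzaldehyde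
Conditions: BnBr, K2CO3, DMF, 60 °C
Reagents that add atoms: benzyl bromide, BrCc1ccccc1
Why: Williamson etherification of the three phenoxides, where the ring has no free carbon, the polar aprotic medium favours O- over C-benzylation, and excess bromide with heating should also reach the hydroxyl chelated between the two carbonyl groups.

Step 4
Reactants: 5 3-acetyl-2,4,6-tris(benzyloxy)-5-methylbenzaldehyde; 6 diethyl (2-oxobutyl)phosphonate
Product: 7 (E)-1-[3-acetyl-2,4,6-tris(benzyloxy)-5-methylphenyl]pent-1-en-3-one
Conditions: LiCl, DBU, MeCN, rt
Reagents that add atoms: none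
Why: Horner–Wadsworth–Emmons olefination under Masamune–Roush conditions, in which the lithium-chelated phosphonate anion should add to the aldehyde and not to the hindered, less electrophilic acetyl ketone, the stabilised carbanion giving the (E)-enone.

Step 5
Reactants: 7 (E)-1-[3-acetyl-2,4,6-tris(benzyloxy)-5-methylphenyl]pent-1-en-3-one
Product: 8 1-[3-acetyl-2,4,6-tris(benzyloxy)-5-methylphenyl]pentan-3-one
Conditions: H2 (1 atm), Pd/C, Ph2S (cat.), EtOAc, rt
Reagents that add atoms: none
Why: Catalytic hydrogenation of the conjugated C=C bond over Pd/C poisoned with diphenyl sulfide, a catalyst system that saturates alkenes without hydrogenolysis of O-benzyl groups or reduction of aryl ketones.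

Step 6
Reactants: 8 1-[3-acetyl-2,4,6-tris(benzyloxy)-5-methylphenyl]pentan-3-one
Product: 9 1-[2,4,6-tris(benzyloxy)-3-(3,3-dimethoxypentyl)-5-methylphenyl]ethanone
Conditions: HC(OMe)3, TsOH·H2O (cat.), MeOH, rt; Et3N
Reagents that add atoms: trimethyl orthoformate, COC(OC)OC; methanol, CO
Why: Acid-catalysed ketalisation with the orthoformate as water scavenger, in which the unhindered dialkyl ketone should react at room temperature while the aryl ketone, shielded by two ortho benzyloxy groups, is left alone.

Step 7
Reactants: 9 1-[2,4,6-tris(benzyloxy)-3-(3,3-dimethoxypentyl)-5-methylphenyl]ethanone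
Product: 10 1-{2,4,6-tris(benzyloxy)-3-[(3E)-3-methoxypent-3-en-1-yl]-5-methylphenyl}ethanone
Conditions: PPTS (cat.), toluene, reflux, 5 Å MS (MeOH trap); Et3N
Reagents that add atoms: none
Why: Acid-catalysed 1,2-elimination of methanol from a dimethyl ketal (ketal cracking), driven by trapping the methanol on molecular sieves, with the benzyl ethers and the acetyl group inert to the buffered acid and no need to separate the enol ether isomers.

Step 8
Reactants: 10 1-{2,4,6-tris(benzyloxy)-3-[(3E)-3-methoxypent-3-en-1-yl]-5-methylphenyl}ethanone; 11 malonyl dichloride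
Product: 13 1-{2,4,6-tris(benzyloxy)-3-[(4,6-dihydroxy-2-methoxy-3-methylphenyl)methyl]-5-methylphenyl}ethanone, via monoacylated acid chloride 12 (not isolated)
Conditions: ClCOCH2COCl (1.2 equiv), Et2O, −20 °C → rt, slow addition of 10; aq. NaHCO3
Reagents that add atoms: none
Why: This is an Effenberger cyclisation, the double C-acylation of a ketone methyl enol ether by malonyl dichloride, which is established for 1-methoxycycloalkenes (bicyclic triones) and should end in an arene when the enol ether is acyclic. The nucleophilic carbon of 10 (future position 3 of ring A) should attack one acid chloride, the oxocarbenium ion then losing a proton to give the β-methoxy enone 12, whose γ-deprotonation makes the carbon bearing the arylmethyl group (future position 5 of ring A) the terminus of a dienol ether. That carbon should attack the second acid chloride, or the acylketene formed from it by loss of HCl, in a 6-(enolendo)-exo-trig closure that forms ring A; two enolisations then aromatise the ring, with the O-methyl kept as the methoxyl at position 4 and the malonyl carbonyls becoming the hydroxyls at positions 2 and 6. No stereocentre is formed, and all regio- and stereoisomers of the enol ether converge. The step needs C- over O-acylation in the ring closure: the enol oxygen is blocked as its methyl ether, so a 2-pyranone can form only after demethylation by chloride, which low temperature and fast aromatisation should outrun, and slow addition of 10 to a slight excess of the dichloride at high dilution keeps the second acylation intramolecular. Ring B should stay out of the reaction because it has no free ring position and its acetyl group, twisted between two benzyloxy groups, does not enolise under these conditions.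

Step 9
Reactants: 13 1-{2,4,6-tris(benzyloxy)-3-[(4,6-dihydroxy-2-methoxy-3-methylphenyl)methyl]-5-methylphenyl}ethanone; 14 butanenitrile
Product: 16 1-{3-[3-acetyl-2,4,6-tris(benzyloxy)-5-methylbenzyl]-2,6-dihydroxy-4-methoxy-5-methylphenyl}butan-1-one, via ketiminium chloride 15 (not isolated)
Conditions: PrCN, ZnCl2, HCl (g), Et2O, 0 °C; then H2O–MeOH, 70 °C
Reagents that add atoms: water, O; hydrogen chloride, Cl (chloride of intermediate 15 only)
Why: Houben–Hoesch acylation, in which the nitrilium species from butanenitrile, ZnCl2 and HCl should attack position 1 of ring A, the only unsubstituted ring carbon, lying between two free hydroxyl groups and para to the methoxyl, hydrolysis of ketiminium salt 15 then giving the ketone, while the weak electrophile and mild Lewis acid should spare the aryl benzyl ethers, the acetyl group and the diarylmethane bridge and cannot O-acylate.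

Step 10
Reactants: 16 1-{3-[3-acetyl-2,4,6-tris(benzyloxy)-5-methylbenzyl]-2,6-dihydroxy-4-methoxy-5-methylphenyl}butan-1-one
Product: 17 1-{3-[(3-acetyl-2,4,6-trihydroxy-5-methylphenyl)methyl]-2,6-dihydroxy-4-methoxy-5-methylphenyl}butan-1-one (target)
Conditions: H2 (1 atm), Pd/C, EtOAc–MeOH, rt
Reagents that add atoms: none
Why: Hydrogenolysis of the three aryl benzyl ethers over Pd/C at room temperature, under which the two aryl ketones, each hydrogen-bonded to ortho hydroxyl groups, and the C–C bonds of the diarylmethane should not be reduced.

**Compound list**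

1 | 2,4,6-trihydroxytoluene | Cc1c(O)cc(O)cc1O | starting material
2 | [(2,4,6-trihydroxy-3-methylphenyl)methylidene]dimethyliminium chloride (formed in step 1, not isolated) | C[N+](C)=Cc1c(O)cc(O)c(C)c1O.[Cl-] | intermediate
3 | 2,4,6-trihydroxy-3-methylbenzaldehyde | Cc1c(O)cc(O)c(C=O)c1O | intermediate
4 | 3-acetyl-2,4,6-trihydroxy-5-methylbenzaldehyde | CC(=O)c1c(O)c(C)c(O)c(C=O)c1O | intermediate
5 | 3-acetyl-2,4,6-tris(benzyloxy)-5-methylbenzaldehyde | CC(=O)c1c(OCc2ccccc2)c(C)c(OCc2ccccc2)c(C=O)c1OCc1ccccc1 | intermediate
6 | diethyl (2-oxobutyl)phosphonate | CCC(=O)CP(=O)(OCC)OCC | starting material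
7 | (E)-1-[3-acetyl-2,4,6-tris(benzyloxy)-5-methylphenyl]pent-1-en-3-one | CCC(=O)/C=C/c1c(OCc2ccccc2)c(C)c(OCc2ccccc2)c(C(C)=O)c1OCc1ccccc1 | intermediate
8 | 1-[3-acetyl-2,4,6-tris(benzyloxy)-5-methylphenyl]pentan-3-one | CCC(=O)CCc1c(OCc2ccccc2)c(C)c(OCc2ccccc2)c(C(C)=O)c1OCc1ccccc1 | intermediate
9 | 1-[2,4,6-tris(benzyloxy)-3-(3,3-dimethoxypentyl)-5-methylphenyl]ethanone | CCC(OC)(OC)CCc1c(OCc2ccccc2)c(C)c(OCc2ccccc2)c(C(C)=O)c1OCc1ccccc1 | intermediate
10 | 1-{2,4,6-tris(benzyloxy)-3-[(3E)-3-methoxypent-3-en-1-yl]-5-methylphenyl}ethanone (used as the isomer mixture, see remark) | C/C=C(/OC)CCc1c(OCc2ccccc2)c(C)c(OCc2ccccc2)c(C(C)=O)c1OCc1ccccc1 | intermediate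
11 | malonyl dichloride | O=C(Cl)CC(=O)Cl | starting material
12 | 7-[3-acetyl-2,4,6-tris(benzyloxy)-5-methylphenyl]-5-methoxy-4-methyl-3-oxohept-4-enoyl chloride (formed in step 8, not isolated; C=C geometry not defined) | COC(CCc1c(OCc2ccccc2)c(C)c(OCc2ccccc2)c(C(C)=O)c1OCc1ccccc1)=C(C)C(=O)CC(=O)Cl | intermediate
13 | 1-{2,4,6-tris(benzyloxy)-3-[(4,6-dihydroxy-2-methoxy-3-methylphenyl)methyl]-5-methylphenyl}ethanone | COc1c(C)c(O)cc(O)c1Cc1c(OCc2ccccc2)c(C)c(OCc2ccccc2)c(C(C)=O)c1OCc1ccccc1 | intermediate
14 | butanenitrile | CCCC#N | starting material
15 | 1-{3-[3-acetyl-2,4,6-tris(benzyloxy)-5-methylbenzyl]-2,6-dihydroxy-4-methoxy-5-methylphenyl}butan-1-iminium chloride (formed in step 9, not isolated) | CCCC(=[NH2+])c1c(O)c(C)c(OC)c(Cc2c(OCc3ccccc3)c(C)c(OCc3ccccc3)c(C(C)=O)c2OCc2ccccc2)c1O.[Cl-] | intermediate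
16 | 1-{3-[3-acetyl-2,4,6-tris(benzyloxy)-5-methylbenzyl]-2,6-dihydroxy-4-methoxy-5-methylphenyl}butan-1-one | CCCC(=O)c1c(O)c(C)c(OC)c(Cc2c(OCc3ccccc3)c(C)c(OCc3ccccc3)c(C(C)=O)c2OCc2ccccc2)c1O | intermediate
17 | 1-{3-[(3-acetyl-2,4,6-trihydroxy-5-methylphenyl)methyl]-2,6-dihydroxy-4-methoxy-5-methylphenyl}butan-1-one | CCCC(=O)c1c(O)c(C)c(OC)c(Cc2c(O)c(C)c(O)c(C(C)=O)c2O)c1O | target

**Step count and risks**

Total steps: 10. Longest linear sequence: 10 steps (1 → 17).

Steps most likely to fail:

Step 8 (key step). The ring closure may go through oxygen after chloride has removed the O-methyl group, which leads to a 2-pyranone. The hydrogen chloride set free may also protonate the enol ether, so that ketone 8 returns at work-up, or the monoacylated chain may react with a second molecule of enol ether. The fallback forms the diarylmethane by Friedel–Crafts benzylation instead of building ring A. It sets out from aldehyde 5, which NaBH4 in THF–MeOH at −20 °C should reduce at the formyl group only, giving 1-[2,4,6-tris(benzyloxy)-3-(hydroxymethyl)-5-methylphenyl]ethanone F1. Ring A is brought in complete: compound 1 is acylated with butanoyl chloride and AlCl3 to 1-(2,4,6-trihydroxy-3-methylphenyl)butan-1-one F2, and its non-chelated hydroxyl para to the acyl group is methylated with one equivalent of Me2SO4 and K2CO3 in acetone to aspidinol F3. F1 and F3 are then joined with catalytic Sc(OTf)3 in CH2Cl2; the benzylic alcohol ionises and should attack the only free ring position of F3. This gives 16, where the route is rejoined, so step 9 is bypassed as well.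

Step 9. The nitrilium electrophile may fail to engage the crowded ring carbon between the two hydroxyl groups of ring A, or long exposure to HCl and ZnCl2 may cause loss or migration of benzyl groups. The fallback removes the benzyl ethers first and then uses a stronger acylating agent on the free polyphenol. It sets out from 13, whose hydrogenolysis (H2, Pd/C, EtOAc) should give 1-{3-[(4,6-dihydroxy-2-methoxy-3-methylphenyl)methyl]-2,4,6-trihydroxy-5-methylphenyl}ethanone F4. Friedel–Crafts acylation of F4 with butanoyl chloride and AlCl3 in nitrobenzene–CH2Cl2 at 0 °C to rt should then go to position 1 of ring A, the only unsubstituted aromatic carbon of the molecule, any O-butanoate rearranging by Fries reaction. This comes back to the route at the target 17.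

Step 7. Methanol loss may stop at an unfavourable equilibrium, the enol ether may hydrolyse back to 8 on isolation, or forcing the acid catalysis may begin to ketalise the acetyl group. The fallback is an irreversible, amine-buffered elimination with a silyl triflate at low temperature, with the acetyl group masked for the moment. It sets out from ketal 9: TMSOTf (2.5 equiv) and iPr2NEt in CH2Cl2 at −20 °C should convert the ketal into the methyl enol ether and at the same time silylate the acetyl group, giving {1-[2,4,6-tris(benzyloxy)-3-[(3E)-3-methoxypent-3-en-1-yl]-5-methylphenyl]ethenyl}oxy(trimethyl)silane F5. K2CO3 in MeOH at 0 °C should then cleave only the silyl enol ether, since methyl enol ethers are stable to base, and the route is rejoined at compound 10.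

**Further compounds**

F1 | step 8 | 1-[2,4,6-tris(benzyloxy)-3-(hydroxymethyl)-5-methylphenyl]ethanone | CC(=O)c1c(OCc2ccccc2)c(C)c(OCc2ccccc2)c(CO)c1OCc1ccccc1
F2 | step 8 | 1-(2,4,6-trihydroxy-3-methylphenyl)butan-1-one | CCCC(=O)c1c(O)cc(O)c(C)c1O
F3 | step 8 | aspidinol, 1-(2,6-dihydroxy-4-methoxy-3-methylphenyl)butan-1-one | CCCC(=O)c1c(O)cc(OC)c(C)c1O
F4 | step 9 | 1-{3-[(4,6-dihydroxy-2-methoxy-3-methylphenyl)methyl]-2,4,6-trihydroxy-5-methylphenyl}ethanone | COc1c(C)c(O)cc(O)c1Cc1c(O)c(C)c(O)c(C(C)=O)c1O
F5 | step 7 | {1-[2,4,6-tris(benzyloxy)-3-[(3E)-3-methoxypent-3-en-1-yl]-5-methylphenyl]ethenyl}oxy(trimethyl)silane | C/C=C(/OC)CCc1c(OCc2ccccc2)c(C)c(OCc2ccccc2)c(C(=C)O[Si](C)(C)C)c1OCc1ccccc1
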